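Right-handed substrate plus right-handed product is an invariant of this closed flask: together they stay at 50.0% of the substrate charged, and the left-handed pair does the same. So the right-handed substrate at any time is a large known term less a small correction, the right-handed product, and I reckon only the correction.

| flask | left-handed substrate | right-handed substrate | partner | protic impurity | free catalyst | remark | time |
|---|---|---|---|---|---|---|---|
| dawn | 0.25 M | 0.25 M | 0.20 M | 0.050 M | 14 mM | run made earlier |  |
| summer | 0.25 M | 0.25 M | 0.20 M | 0.050 M | 26 mM | run made earlier |  |
| autumn | 0.25 M | 0.25 M | 0.20 M | 0.050 M | 41 mM | run made earlier |  |
| amber | 0.25 M | 0.25 M | 0.200 M | 0.0500 M | 12 mM |  | 50 min |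
| red | 0.25 M | 0.25 M | 0.200 M | 0.0500 M | 24 mM |  | 50 min |
| green | 0.25 M | 0.25 M | 0.200 M | 0.0500 M | 48 mM |  | 50 min |

| run | time / min | left-handed product / % | right-handed substrate / % | right-handed product / % | left-handed substrate / % |
|---|---|---|---|---|---|
| dawn | 2.00 | 10 | 52 | 2 | 42 |
| dawn | 5.00 | 11 | 45 | 0 | 40 |
| dawn | 10.0 | 19 | 46 | 0 | 31 |
| dawn | 25.0 | 21 | 49 | 0 | 32 |
| summer | 6.00 | 16 | 51 | 0 | 30 |
| summer | 12.0 | 21 | 47 | 0 | 29 |
| summer | 20.0 | 22 | 48 | 0 | 29 |
| summer | 25.0 | 24 | 50 | 0 | 30 |
| autumn | 6.00 | 26 | 51 | 0 | 29 |
| autumn | 12.0 | 21 | 50 | 0 | 22 |
| autumn | 20.0 | 27 | 47 | 0 | 25 |
| autumn | 25.0 | 32 | 50 | 2 | 22 |

(standard deviation of a reading: 2 percentage points)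

- free catalyst is single-handed; left-handed substrate and right-handed substrate are mirror images of each other, charged as a racemate, each of them at the stated concentration
- the earlier runs were read with a standard deviation of 2 percentage points
- steps thought possible: partner + free catalyst + left-handed substrate -> free catalyst + left-handed product; partner + free catalyst + right-handed substrate -> free catalyst + right-handed product; free catalyst -> spent catalyst; partner + protic impurity -> quenched reagent

* which of these there is most of at the end, counted by the substrate in it, amber (right-handed substrate / right-handed product / left-handed product / left-handed substrate)
* which of these there is most of at the end, counted by the substrate in it, red (right-handed substrate / right-handed product / left-handed product / left-handed substrate)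
* which of these there is most of at the end, counted by the substrate in it, green (right-handed substrate / right-handed product / left-handed product / left-handed substrate)
* amount of the one of these that there is most of at the end, in percent of the left-handed substrate and right-handed substrate together charged, amber
* amount of the one of these that there is most of at the end, in percent of the left-handed substrate and right-handed substrate together charged, red
* amount of the one of these that there is most of at the end, in percent of the left-handed substrate and right-handed substrate together charged, green

I follow the dawn run in slow motion. In the first instants, at 2.00 min, left-handed product reads 10% and right-handed product 2%, which is the size of the scatter of one reading, 2 percentage points. In the middle, at 10.0 min, left-handed product reads 19%. At 25.0 min it reads 21%, a gain of 2 points, the size of the scatter, while left-handed substrate still reads 32%.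

The last readings climb with the catalyst charge, from 21% through 24% to 32%, so I borrow them for amber, red and green in that order. I define the leak as right-handed product formed per left-handed product formed, taken over the last readings of the three runs: 2.60%. It is roughly the inverse of the selectivity factor of this kinetic resolution, and it is only a rough reading, since its numerator is one reading of 2%.

The corrections are then 0.55 points, 0.62 points and 0.83 points, and I expect right-handed substrate at 49.5%, 49.4% and 49.2%. The other contenders are lower than that, with left-handed substrate reckoned at 29.0% in amber and left-handed product borrowed at 32% in green, so I name right-handed substrate.

The forecast names right-handed substrate for amber, right-handed substrate for red and right-handed substrate for green, at 49.7%, 49.5% and 49.2%, on the ground that “the catalyst takes almost only the left-handed substrate”. Its amber figure stands above mine by 0.20 points.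

The flasks give right-handed substrate, right-handed substrate and right-handed substrate for amber, red and green, at 49.7%, 49.5% and 49.3%.

    partner + free catalyst + left-handed substrate → free catalyst + left-handed product (k = 0.670 M⁻² s⁻¹)
    partner + free catalyst + right-handed substrate → free catalyst + right-handed product (k = 0.0110 M⁻² s⁻¹)
    free catalyst → spent catalyst (k = 0.00250 s⁻¹)
    partner + protic impurity → quenched reagent (k = 0.0250 M⁻¹ s⁻¹)

In amber the left-handed step ran while free catalyst lasted: that catalyst has a half-life of 4.6 min, and by 10.0 min the step had 88% of its turnover up to the asked time behind it. By 25.0 min free catalyst stood at 2.35% of its charge and left-handed product at 15.8%, and at 50.0 min 34% of the partner was still there. The leak on amber's own left-handed product gives 0.416%, against 0.316% of right-handed product. Amber's right-handed substrate stays within 6 points of itself for catalyst from 1.5 mM to 96 mM at least.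

Amber with 0.34 M of partner makes 25.5% of left-handed product, so the leak gives 0.663% of right-handed product and right-handed substrate near 49.3%. The computed flask holds 0.584% of right-handed product and 49.4% of right-handed substrate.

The readings stem from a simulated flask with constants of no real substance, and the scatter is random.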